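**Retrosynthetic overview**

1. Numbering used below (labdane-type): ring B = C5–C10, lactone carbons C1 and C2, acid C3/C4, side chain C11–C16. The side chain is cut back to a C9 aldehyde (methallylboration, ozonolysis, chelation-controlled vinyl addition), and the aldehyde carbon to a C9 ketone (methylenation, hydroboration).
2. The 6-hydroxyl is cut back to a C6 ketone, which leaves the bicyclic dione lactone 10 (2-oxabicyclo[3.3.1]nonane-3,7,9-trione core).
3. Key disconnection: the acetate bridge CH2–C(=O)–O is taken off C10 and C8 in one operation, back to the monocyclic silyl enol ether 5 and tert-butyl bromoacetate 6.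
4. Enabling feature: in ring B the carbonyl carbon C9 has C10 and C8 as its two α-carbons. C10 is the enolate carbon (nucleophile for the CH2–C10 bond). C8 is also the β-carbon of the masked C6 enone (C8=C7–C6=O of a 2-ene-1,4-dione), so it is the electrophile for the carboxylate oxygen. The two-carbon unit therefore spans the one-carbon bridge C9 and closes the lactone ring.
5. Ring order: ring B is taken from the arene of 2,6-dimethylphenol (dearomatised to a quinone monoketal; C5 side chain by asymmetric Mukaiyama–Michael addition); the lactone ring is closed second, in the key step.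

Key step: step 3

Remark (assumptions): β is the face of ring B that carries the C8 and C10 methyl groups, α is the face of the lactone bridge; the (S)-oxazaborolidinium catalyst of step 2 is assumed to select the face that gives (S)-5, and if the sense is opposite its antipode is used with nothing else changed.

**Route**

Step 1
Reactants: 1 2,6-dimethylphenol
Product: 3 4,4-dimethoxy-2,6-dimethylcyclohexa-2,5-dien-1-one, via 4-methoxy-2,6-dimethylphenol 2 (not isolated)
Conditions: PhI(OAc)2 (2.2 equiv), MeOH, 0 °C → rt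
Reagents that add atoms: methanol (CO)
Why: Oxidative dearomatisation of a phenol with PhI(OAc)2 in methanol, in which the first oxidation should place a methoxy group para to the hydroxyl and the second should trap the phenoxenium ion with methanol at the same carbon, giving the quinone monoketal with the future C6 carbonyl masked and the C9 carbonyl free; no stereocentre is formed.

Step 2
Reactants: 3 4,4-dimethoxy-2,6-dimethylcyclohexa-2,5-dien-1-one, 4 1-methoxy-2-methyl-1-(trimethylsilyloxy)prop-1-ene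
Product: 5 methyl 2-[(1S)-6,6-dimethoxy-2,4-dimethyl-3-(trimethylsilyloxy)cyclohexa-2,4-dien-1-yl]-2-methylpropanoate
Conditions: (S)-3,3-diphenyl-1-(o-tolyl)tetrahydro-1H,3H-pyrrolo[1,2-c][1,3,2]oxazaborole (20 mol %), HNTf2 (20 mol %), Ph3PO (25 mol %), toluene, −40 °C; Et3N quench
Reagents that add atoms: none
Why: Catalytic enantioselective Mukaiyama–Michael addition, in which the chiral oxazaborolidinium ion binds the C9 carbonyl of the prochiral dienone and differentiates the two enantiotopic faces of each β-carbon, so that the ketene silyl acetal should add at C5 (C4–C5 bond, (S) stereocentre) and silyl transfer should give the C9 silyl enol ether.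

Step 3
Reactants: 5 methyl 2-[(1S)-6,6-dimethoxy-2,4-dimethyl-3-(trimethylsilyloxy)cyclohexa-2,4-dien-1-yl]-2-methylpropanoate, 6 tert-butyl bromoacetate
Product: 10 methyl 2-[(1S,5R,6S)-1,5-dimethyl-3,7,9-trioxo-2-oxabicyclo[3.3.1]nonan-6-yl]-2-methylpropanoate, via potassium enolate 7 (not isolated), via alkylated ketal ester 8 (not isolated), via enedione acid 9 (not isolated)
Conditions: KOtBu, THF, −40 °C; then 6, −40 → 0 °C; solvent exchange, then CF3CO2H–CH2Cl2–H2O (10:10:1), 0 °C → rt
Reagents that add atoms: water (O)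
Why: KOtBu cleaves the silyl enol ether to the regiodefined C9 enolate 7, which is C-alkylated by 6 at C10 (SN2 enolate alkylation, CH2–C10 bond); CF3CO2H then cleaves the ketal and the tert-butyl ester to unmask the 2-ene-1,4-dione acid 9, whose carboxyl group adds to C8 in an intramolecular oxa-Michael addition (O–C8 bond). The closest known reaction types are the alkylation of silyl-enol-ether-derived enolates with α-halo esters and the lactonisation of carboxylic acids onto enones. The lactone ring closes in the 6-exo-trig mode. C10 is set by the C5 stereocentre, because the electrophile approaches the enolate face opposite the bulky C5 side chain (acetate arm trans to it), and C8 is set by the tether, because the carboxyl group anchored on C10 can reach C8 only from the same face (cis bridge). The step needs alkylation at C10 only and addition at C8 rather than C7: the first is secured because C10 is the only enolate carbon (C8 is still olefinic), the second by ring size (six- against seven-membered). Unmasking the enedione only after C10 has become quaternary keeps the ring from tautomerising to a hydroquinone.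

Step 4
Reactants: 10 methyl 2-[(1S,5R,6S)-1,5-dimethyl-3,7,9-trioxo-2-oxabicyclo[3.3.1]nonan-6-yl]-2-methylpropanoate
Product: 11 methyl 2-[(1S,5R,6S,7R)-7-hydroxy-1,5-dimethyl-3,9-dioxo-2-oxabicyclo[3.3.1]nonan-6-yl]-2-methylpropanoate
Conditions: (S)-1-methyl-3,3-diphenyltetrahydro-1H,3H-pyrrolo[1,2-c][1,3,2]oxazaborole (0.3 equiv), BH3·SMe2, THF, −30 °C; MeOH quench
Reagents that add atoms: none
Why: Corey–Bakshi–Shibata reduction, in which the catalyst–borane complex should reduce only the C6 ketone (the C9 ketone lies between two quaternary carbons) and, with the C5 flank as the large and the C7 methylene as the small group, deliver hydride to the β-face to give the 6α-alcohol under reagent control.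

Step 5
Reactants: 11 methyl 2-[(1S,5R,6S,7R)-7-hydroxy-1,5-dimethyl-3,9-dioxo-2-oxabicyclo[3.3.1]nonan-6-yl]-2-methylpropanoate
Product: 12 methyl 2-[(1S,5R,6S,7R)-7-(tert-butyldimethylsilyloxy)-1,5-dimethyl-3,9-dioxo-2-oxabicyclo[3.3.1]nonan-6-yl]-2-methylpropanoate
Conditions: TBSOTf, 2,6-lutidine, CH2Cl2, 0 °C
Reagents that add atoms: tert-butyldimethylsilyl trifluoromethanesulfonate (CC(C)(C)[Si](C)(C)OS(=O)(=O)C(F)(F)F)
Why: Silylation of a hindered secondary alcohol with a silyl triflate, which keeps the 6α-oxygen from attacking the nearby lactone carbonyl in the basic steps that follow; no stereocentre is touched.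

Step 6
Reactants: 12 methyl 2-[(1S,5R,6S,7R)-7-(tert-butyldimethylsilyloxy)-1,5-dimethyl-3,9-dioxo-2-oxabicyclo[3.3.1]nonan-6-yl]-2-methylpropanoate
Product: 13 methyl 2-[(1S,5R,6S,7R)-7-(tert-butyldimethylsilyloxy)-1,5-dimethyl-9-methylidene-3-oxo-2-oxabicyclo[3.3.1]nonan-6-yl]-2-methylpropanoate
Conditions: Zn, CH2Br2, TiCl4, THF/CH2Cl2, 0 °C → rt
Reagents that add atoms: dibromomethane (BrCBr)
Why: Takai–Lombardo methylenation, whose small, non-basic titanium–zinc methylene reagent should convert the hindered, non-enolisable C9 ketone into the exocyclic alkene without touching the lactone, the ester or the silyl ether.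

Step 7
Reactants: 13 methyl 2-[(1S,5R,6S,7R)-7-(tert-butyldimethylsilyloxy)-1,5-dimethyl-9-methylidene-3-oxo-2-oxabicyclo[3.3.1]nonan-6-yl]-2-methylpropanoate
Product: 15 methyl 2-[(1S,5R,6S,7R,9R)-7-(tert-butyldimethylsilyloxy)-9-(hydroxymethyl)-1,5-dimethyl-3-oxo-2-oxabicyclo[3.3.1]nonan-6-yl]-2-methylpropanoate, via C11 alkylborane 14 (not isolated)
Conditions: BH3·THF, THF, 0 °C; then H2O2, aq. NaHCO3, 0 °C
Reagents that add atoms: hydrogen peroxide (OO)
Why: Hydroboration–oxidation, in which borane should add anti-Markovnikov to the 1,1-disubstituted alkene from the α-face (over the flat lactone ring, away from the C5 side chain and the C6 hydrogen on the carbocycle side), so that hydrogen enters C9 from the α-face and the CH2OH group ends up β.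

Step 8
Reactants: 15 methyl 2-[(1S,5R,6S,7R,9R)-7-(tert-butyldimethylsilyloxy)-9-(hydroxymethyl)-1,5-dimethyl-3-oxo-2-oxabicyclo[3.3.1]nonan-6-yl]-2-methylpropanoate
Product: 16 methyl 2-[(1S,5R,6S,7R,9S)-7-(tert-butyldimethylsilyloxy)-9-formyl-1,5-dimethyl-3-oxo-2-oxabicyclo[3.3.1]nonan-6-yl]-2-methylpropanoate
Conditions: Dess–Martin periodinane, NaHCO3, CH2Cl2, 0 °C → rt
Reagents that add atoms: none
Why: Dess–Martin oxidation of the primary alcohol under buffered, non-enolising conditions, so the C9 stereocentre next to the new aldehyde should not epimerise (the descriptor changes only through the priority rules).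

Step 9
Reactants: 16 methyl 2-[(1S,5R,6S,7R,9S)-7-(tert-butyldimethylsilyloxy)-9-formyl-1,5-dimethyl-3-oxo-2-oxabicyclo[3.3.1]nonan-6-yl]-2-methylpropanoate, 17 2-methylallylmagnesium chloride
Product: 19 methyl 2-[(1S,5R,6S,7R,9R)-7-(tert-butyldimethylsilyloxy)-9-[(1S)-1-hydroxy-3-methylbut-3-en-1-yl]-1,5-dimethyl-3-oxo-2-oxabicyclo[3.3.1]nonan-6-yl]-2-methylpropanoate, via B-methallyldiisopinocampheylborane 18 (not isolated)
Conditions: (−)-B-methoxydiisopinocampheylborane (from (+)-α-pinene), 17, Et2O, 0 °C; then 16, −78 °C; then H2O2, aq. NaOAc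
Reagents that add atoms: none
Why: Brown allylboration (methallyl variant), in which the chair transition state of the pinene-derived borane should direct attack to the si face of the hindered aldehyde and give the (11S) homoallylic alcohol under reagent control without epimerising C9.

Step 10
Reactants: 19 methyl 2-[(1S,5R,6S,7R,9R)-7-(tert-butyldimethylsilyloxy)-9-[(1S)-1-hydroxy-3-methylbut-3-en-1-yl]-1,5-dimethyl-3-oxo-2-oxabicyclo[3.3.1]nonan-6-yl]-2-methylpropanoate
Product: 21 methyl 2-[(1S,5R,6S,7R,9R)-7-(tert-butyldimethylsilyloxy)-9-[(1S)-1-hydroxy-3-oxobutyl]-1,5-dimethyl-3-oxo-2-oxabicyclo[3.3.1]nonan-6-yl]-2-methylpropanoate, via ozonide 20 (not isolated)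
Conditions: O3, CH2Cl2, −78 °C; then PPh3, −78 °C → rt
Reagents that add atoms: ozone ([O-][O+]=O)
Why: Ozonolysis with reductive work-up of the only alkene in the molecule should give the β-hydroxy methyl ketone (C13 carbonyl, C16 methyl) and leave all stereocentres untouched.

Step 11
Reactants: 21 methyl 2-[(1S,5R,6S,7R,9R)-7-(tert-butyldimethylsilyloxy)-9-[(1S)-1-hydroxy-3-oxobutyl]-1,5-dimethyl-3-oxo-2-oxabicyclo[3.3.1]nonan-6-yl]-2-methylpropanoate, 22 vinylmagnesium bromide
Product: 23 methyl 2-[(1S,5R,6S,7R,9R)-7-(tert-butyldimethylsilyloxy)-9-[(1S,3S)-1,3-dihydroxy-3-methylpent-4-en-1-yl]-1,5-dimethyl-3-oxo-2-oxabicyclo[3.3.1]nonan-6-yl]-2-methylpropanoate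
Conditions: 22 (4 equiv), THF, −78 °C; then H2O
Reagents that add atoms: none
Why: Chelation-controlled Grignard addition, in which the magnesium alkoxide of the C11 hydroxyl should chelate the C13 ketone in a six-membered ring and the vinyl group should attack the face anti to the C11 substituent, giving the two hydroxyls syn when the C13 methyl is drawn in the chain, which is (13S); at −78 °C the chelated ketone should react before the lactone and the hindered ester.

Step 12
Reactants: 23 methyl 2-[(1S,5R,6S,7R,9R)-7-(tert-butyldimethylsilyloxy)-9-[(1S,3S)-1,3-dihydroxy-3-methylpent-4-en-1-yl]-1,5-dimethyl-3-oxo-2-oxabicyclo[3.3.1]nonan-6-yl]-2-methylpropanoate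
Product: 24 2-[(1S,5R,6S,7R,9R)-7-(tert-butyldimethylsilyloxy)-9-[(1S,3S)-1,3-dihydroxy-3-methylpent-4-en-1-yl]-1,5-dimethyl-3-oxo-2-oxabicyclo[3.3.1]nonan-6-yl]-2-methylpropanoic acid
Conditions: NaSEt, DMF, 80 °C; then aq. HCl to pH 3, 0 °C
Reagents that add atoms: none
Why: SN2 demethylation of a hindered α,α-dimethyl methyl ester, in which the soft thiolate attacks the methyl carbon, so the crowded acyl carbon is not involved and the lactone (tertiary alkyl oxygen) and the silyl ether should stay intact.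

Step 13
Reactants: 24 2-[(1S,5R,6S,7R,9R)-7-(tert-butyldimethylsilyloxy)-9-[(1S,3S)-1,3-dihydroxy-3-methylpent-4-en-1-yl]-1,5-dimethyl-3-oxo-2-oxabicyclo[3.3.1]nonan-6-yl]-2-methylpropanoic acid
Product: 25 2-[(1S,5R,6S,7R,9R)-9-[(1S,3S)-1,3-dihydroxy-3-methylpent-4-en-1-yl]-7-hydroxy-1,5-dimethyl-3-oxo-2-oxabicyclo[3.3.1]nonan-6-yl]-2-methylpropanoic acid (CNP0297019.2)
Conditions: HF·pyridine, pyridine, THF, 0 °C → rt
Reagents that add atoms: none
Why: Fluoride-mediated cleavage of the silyl ether under pyridine-buffered conditions, placed last so that the free 6α-hydroxyl never meets base next to the lactone; the tertiary allylic alcohol and all stereocentres should be unaffected.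

**Compound list**

1 | 2,6-dimethylphenol | Cc1cccc(C)c1O | starting material
2 | 4-methoxy-2,6-dimethylphenol | COc1cc(C)c(O)c(C)c1 | intermediate
3 | 4,4-dimethoxy-2,6-dimethylcyclohexa-2,5-dien-1-one | COC1(OC)C=C(C)C(=O)C(C)=C1 | intermediate
4 | 1-methoxy-2-methyl-1-(trimethylsilyloxy)prop-1-ene | COC(O[Si](C)(C)C)=C(C)C | starting material
5 | methyl 2-[(1S)-6,6-dimethoxy-2,4-dimethyl-3-(trimethylsilyloxy)cyclohexa-2,4-dien-1-yl]-2-methylpropanoate | COC(=O)C(C)(C)[C@@H]1C(C)=C(O[Si](C)(C)C)C(C)=CC1(OC)OC | intermediate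
6 | tert-butyl bromoacetate | CC(C)(C)OC(=O)CBr | starting material
7 | potassium C9 enolate of 5 (K in place of Me3Si) | COC(=O)C(C)(C)[C@@H]1C(C)=C([O-])C(C)=CC1(OC)OC.[K+] | intermediate
8 | methyl 2-[(1S,2R)-2-(2-tert-butoxy-2-oxoethyl)-6,6-dimethoxy-2,4-dimethyl-3-oxocyclohex-4-en-1-yl]-2-methylpropanoate | COC(=O)C(C)(C)[C@@H]1[C@@](C)(CC(=O)OC(C)(C)C)C(=O)C(C)=CC1(OC)OC | intermediate
9 | 2-[(1R,6S)-6-(1-methoxy-2-methyl-1-oxopropan-2-yl)-1,3-dimethyl-2,5-dioxocyclohex-3-en-1-yl]acetic acid | COC(=O)C(C)(C)[C@@H]1[C@@](C)(CC(=O)O)C(=O)C(C)=CC1=O | intermediate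
10 | methyl 2-[(1S,5R,6S)-1,5-dimethyl-3,7,9-trioxo-2-oxabicyclo[3.3.1]nonan-6-yl]-2-methylpropanoate (lactone bridge α, C5 side chain β) | O=C1[C@]2(C)CC(=O)O[C@@]1(C)CC(=O)[C@@H]2C(C)(C)C(=O)OC | intermediate
11 | methyl 2-[(1S,5R,6S,7R)-7-hydroxy-1,5-dimethyl-3,9-dioxo-2-oxabicyclo[3.3.1]nonan-6-yl]-2-methylpropanoate (6α-OH) | O=C1[C@]2(C)CC(=O)O[C@@]1(C)C[C@@H](O)[C@@H]2C(C)(C)C(=O)OC | intermediate
12 | methyl 2-[(1S,5R,6S,7R)-7-(tert-butyldimethylsilyloxy)-1,5-dimethyl-3,9-dioxo-2-oxabicyclo[3.3.1]nonan-6-yl]-2-methylpropanoate | O=C1[C@]2(C)CC(=O)O[C@@]1(C)C[C@@H](O[Si](C)(C)C(C)(C)C)[C@@H]2C(C)(C)C(=O)OC | intermediate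
13 | methyl 2-[(1S,5R,6S,7R)-7-(tert-butyldimethylsilyloxy)-1,5-dimethyl-9-methylidene-3-oxo-2-oxabicyclo[3.3.1]nonan-6-yl]-2-methylpropanoate | C=C1[C@]2(C)CC(=O)O[C@@]1(C)C[C@@H](O[Si](C)(C)C(C)(C)C)[C@@H]2C(C)(C)C(=O)OC | intermediate
14 | C11 alkylborane from 13 (BH2 on the new CH2, H9 α) | BC[C@H]1[C@]2(C)CC(=O)O[C@@]1(C)C[C@@H](O[Si](C)(C)C(C)(C)C)[C@@H]2C(C)(C)C(=O)OC | intermediate
15 | methyl 2-[(1S,5R,6S,7R,9R)-7-(tert-butyldimethylsilyloxy)-9-(hydroxymethyl)-1,5-dimethyl-3-oxo-2-oxabicyclo[3.3.1]nonan-6-yl]-2-methylpropanoate | OC[C@H]1[C@]2(C)CC(=O)O[C@@]1(C)C[C@@H](O[Si](C)(C)C(C)(C)C)[C@@H]2C(C)(C)C(=O)OC | intermediate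
16 | methyl 2-[(1S,5R,6S,7R,9S)-7-(tert-butyldimethylsilyloxy)-9-formyl-1,5-dimethyl-3-oxo-2-oxabicyclo[3.3.1]nonan-6-yl]-2-methylpropanoate | O=C[C@H]1[C@]2(C)CC(=O)O[C@@]1(C)C[C@@H](O[Si](C)(C)C(C)(C)C)[C@@H]2C(C)(C)C(=O)OC | intermediate
17 | 2-methylallylmagnesium chloride | CC(=C)C[Mg]Cl | starting material
18 | (−)-B-(2-methylallyl)diisopinocampheylborane | CC(=C)CB([C@@H]1C[C@@H]2C[C@H]([C@H]1C)C2(C)C)[C@@H]1C[C@@H]2C[C@H]([C@H]1C)C2(C)C | intermediate
19 | methyl 2-[(1S,5R,6S,7R,9R)-7-(tert-butyldimethylsilyloxy)-9-[(1S)-1-hydroxy-3-methylbut-3-en-1-yl]-1,5-dimethyl-3-oxo-2-oxabicyclo[3.3.1]nonan-6-yl]-2-methylpropanoate | CC(=C)C[C@H](O)[C@H]1[C@]2(C)CC(=O)O[C@@]1(C)C[C@@H](O[Si](C)(C)C(C)(C)C)[C@@H]2C(C)(C)C(=O)OC | intermediate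
20 | secondary ozonide of 19 (3-methyl-1,2,4-trioxolan-3-yl in place of the isopropenyl group; configuration at the trioxolane carbon undefined) | CC1(OCOO1)C[C@H](O)[C@H]1[C@]2(C)CC(=O)O[C@@]1(C)C[C@@H](O[Si](C)(C)C(C)(C)C)[C@@H]2C(C)(C)C(=O)OC | intermediate
21 | methyl 2-[(1S,5R,6S,7R,9R)-7-(tert-butyldimethylsilyloxy)-9-[(1S)-1-hydroxy-3-oxobutyl]-1,5-dimethyl-3-oxo-2-oxabicyclo[3.3.1]nonan-6-yl]-2-methylpropanoate | CC(=O)C[C@H](O)[C@H]1[C@]2(C)CC(=O)O[C@@]1(C)C[C@@H](O[Si](C)(C)C(C)(C)C)[C@@H]2C(C)(C)C(=O)OC | intermediate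
22 | vinylmagnesium bromide | C=C[Mg]Br | starting material
23 | methyl 2-[(1S,5R,6S,7R,9R)-7-(tert-butyldimethylsilyloxy)-9-[(1S,3S)-1,3-dihydroxy-3-methylpent-4-en-1-yl]-1,5-dimethyl-3-oxo-2-oxabicyclo[3.3.1]nonan-6-yl]-2-methylpropanoate | C=C[C@@](C)(O)C[C@H](O)[C@H]1[C@]2(C)CC(=O)O[C@@]1(C)C[C@@H](O[Si](C)(C)C(C)(C)C)[C@@H]2C(C)(C)C(=O)OC | intermediate
24 | 2-[(1S,5R,6S,7R,9R)-7-(tert-butyldimethylsilyloxy)-9-[(1S,3S)-1,3-dihydroxy-3-methylpent-4-en-1-yl]-1,5-dimethyl-3-oxo-2-oxabicyclo[3.3.1]nonan-6-yl]-2-methylpropanoic acid | C=C[C@@](C)(O)C[C@H](O)[C@H]1[C@]2(C)CC(=O)O[C@@]1(C)C[C@@H](O[Si](C)(C)C(C)(C)C)[C@@H]2C(C)(C)C(=O)O | intermediate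
25 | 2-[(1S,5R,6S,7R,9R)-9-[(1S,3S)-1,3-dihydroxy-3-methylpent-4-en-1-yl]-7-hydroxy-1,5-dimethyl-3-oxo-2-oxabicyclo[3.3.1]nonan-6-yl]-2-methylpropanoic acid | C=C[C@@](C)(O)C[C@H](O)[C@H]1[C@]2(C)CC(=O)O[C@@]1(C)C[C@@H](O)[C@@H]2C(C)(C)C(=O)O | target

**Step count and risks**

Total step count: 13. Longest linear sequence: 13 steps (1 → 25).

The three steps most likely to fail:

Step 3. What may go wrong: reversal of the oxa-Michael addition (retro-addition back to the enedione acid), or O- instead of C-alkylation of the enolate. Fallback (oxidative instead of conjugate C–O bond formation): it sets out from 5 and comes back to the route at 10. Only the alkylation stage is run (KOtBu; 6) and alkylated ketal ester 8 is isolated. Hydrogenation (H2, Pd on carbon, EtOAc) should saturate the C7=C8 bond to give the saturated ketal ester F5. CF3CO2H/H2O should then remove the ketal and the tert-butyl ester to give the saturated dione acid F6. Oxidative α-lactonisation (Bu4NI cat., tert-butyl hydroperoxide, EtOAc, 50 °C) should iodinate C8, the only enolisable α-carbon of the C9 ketone, and the carboxylate should displace iodide in the six-membered mode, closing the same lactone irreversibly to give 10.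

Step 2. What may go wrong: loss of methanol from the adduct under the Lewis acid (aromatisation to a 4-methoxyphenol), and weak discrimination of the two enantiotopic faces of each β-carbon. Fallback (auxiliary control under basic conditions instead of Lewis acid catalysis): it sets out from 3 and comes back to the route at 9. Transketalisation of 3 with threo-1,2-diphenylethane-1,2-diol (enantiomer chosen for the (S) configuration at C5 of F2; pyridinium p-toluenesulfonate, benzene, reflux) should give the C2-symmetric spiro-dioxolane dienone F1. The lithium enolate of methyl isobutyrate (LDA, THF, −78 → −30 °C) should add 1,4 to the β-carbon on the face not shielded by the neighbouring phenyl group, and Me3SiCl should trap the product as silyl enol ether F2. Under the conditions of step 3, F2 should pass through potassium enolate F3 and alkylated dioxolane ester F4, and the CF3CO2H stage should release the diol to give enedione acid 9, which closes to 10 as before.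

Step 4. What may go wrong: poor facial selectivity, that is hydride delivery to the more open α-face of C6 against the catalyst, which would give the 6β-alcohol. Fallback (inversion instead of direct delivery): it sets out from 10 and comes back to the route at 11. NaBH4 (MeOH, −78 °C) is allowed to follow the substrate bias to the 6β-alcohol F7. A Mitsunobu reaction (4-nitrobenzoic acid, PPh3, diisopropyl azodicarboxylate, toluene) should invert C6 by attack from the open α-face to give the 6α-nitrobenzoate F8. NaN3 in MeOH should then cleave the nitrobenzoate without opening the lactone and give 11.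

Further compounds
F1 | step 2 | trans-7,9-dimethyl-2,3-diphenyl-1,4-dioxaspiro[4.5]deca-6,9-dien-8-one (one enantiomer; dioxolane stereochemistry not shown in F1–F4) | O=C1C(C)=CC2(OC(c3ccccc3)C(c3ccccc3)O2)C=C1C
F2 | step 2 | silyl enol ether analogue of 5 with the trans-diphenyldioxolane in place of the dimethyl ketal | COC(=O)C(C)(C)[C@@H]1C(C)=C(O[Si](C)(C)C)C(C)=CC12OC(c3ccccc3)C(c3ccccc3)O2
F3 | step 2 | potassium enolate of F2 | COC(=O)C(C)(C)[C@@H]1C(C)=C([O-])C(C)=CC12OC(c3ccccc3)C(c3ccccc3)O2.[K+]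
F4 | step 2 | alkylated dioxolane ester (8 with the trans-diphenyldioxolane in place of the dimethyl ketal) | COC(=O)C(C)(C)[C@@H]1[C@@](C)(CC(=O)OC(C)(C)C)C(=O)C(C)=CC12OC(c3ccccc3)C(c3ccccc3)O2
F5 | step 3 | methyl 2-[(1S,2R)-2-(2-tert-butoxy-2-oxoethyl)-6,6-dimethoxy-2,4-dimethyl-3-oxocyclohexyl]-2-methylpropanoate (C4 epimers) | COC(=O)C(C)(C)[C@@H]1[C@@](C)(CC(=O)OC(C)(C)C)C(=O)C(C)CC1(OC)OC
F6 | step 3 | 2-[(1R,6S)-6-(1-methoxy-2-methyl-1-oxopropan-2-yl)-1,3-dimethyl-2,5-dioxocyclohexyl]acetic acid (C3 epimers) | COC(=O)C(C)(C)[C@@H]1[C@@](C)(CC(=O)O)C(=O)C(C)CC1=O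
F7 | step 4 | methyl 2-[(1S,5R,6S,7S)-7-hydroxy-1,5-dimethyl-3,9-dioxo-2-oxabicyclo[3.3.1]nonan-6-yl]-2-methylpropanoate (6β-OH) | O=C1[C@]2(C)CC(=O)O[C@@]1(C)C[C@H](O)[C@@H]2C(C)(C)C(=O)OC
F8 | step 4 | 4-nitrobenzoate of 11 (6α-ester) | O=C1[C@]2(C)CC(=O)O[C@@]1(C)C[C@@H](OC(=O)c3ccc(cc3)[N+](=O)[O-])[C@@H]2C(C)(C)C(=O)OC
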